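**Assumption (remark on the chemistry):** kazinol N has no stereocentre, so the only stereochemical element the route must control is the Z geometry of one alkene in the key-step precursor. 5-Methylhex-4-en-1-yne is treated as not purchasable and is made in step 5.

## The problem

Kazinol N is an achiral 1,3-diarylpropane. Ring A (4-hydroxy-2-methoxyphenyl) is joined by a three-carbon chain to C6 of a 2,2-dimethyl-2H-chromene (benzene ring B fused to pyran ring C). Ring B carries five contiguous substituents and a single hydrogen: the chain at C6, prenyl at C5, the pyran vinyl carbon at C4a, the pyran oxygen at C8a and a free hydroxyl at C8. The prenyl group sits at the most hindered position, between the chain and the peri C4=C3 alkene; it is para to the C8 hydroxyl, but the free ortho position C7 competes in any electrophilic or sigmatropic prenylation. There is no stereocentre to set, but the molecule is fragile. The catechol monoether oxidises easily as its phenoxide. The chromene and prenyl alkenes forbid hydrogenation, strong acid and late electrophilic oxidants. Two phenols must be freed while the ring A methyl ether stays, so O-demethylation cannot end the route.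

The feature that opens the problem is the edge C6(alkyl)–C7(H)–C8(O)–C8a(O) of ring B. It is the C6–C5–C4–C3 diene of a 6-alkyl-4-hydroxy-2-pyrone with one more oxygen at C3. The two remaining ring B carbons, C5 and C4a, carry only carbon substituents and can come from an alkyne. The ring C atoms O1–C2(Me2)–C3=C4 form a four-atom tether with a cis alkene that links the pyrone C3 oxygen to that alkyne.

## Retrosynthesis

Target 20 is taken back to its bis(triisopropylsilyl) ether 19. Only two O–Si bonds are cut. The same silyl group on both phenols allows one fluoride step at the end and survives organozinc, enolate, base and heat earlier.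

19 is cut at C4a–C8a and C5–C6 (chromene numbering), and CO2 is put back as a lactone bridge between C8a and C6. This leads through bicyclic lactone 18 to the monocyclic pyrone 17, whose C3 oxygen carries the chain O–CMe2–CH=CH–C≡C–CH2–CH=CMe2. The other ways to map a pyrone onto ring B put the alkyne on C5/C6 or C6/C7; they need an unactivated intermolecular alkyne or an ynol ether, and none builds ring C. The chosen cut uses an alkyne with two carbon substituents and a tether made only of atoms of the target. 17 has neither ring B nor ring C. The forward reaction must be an intramolecular Diels–Alder reaction followed by loss of CO2 that tolerates a tertiary allylic ether at the required temperature.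

17 comes from the 4-hydroxypyrone 16 by O-silylation. 16 is cut at the bond between pyrone C3 and the ether oxygen, giving diazo compound 8 and tertiary alcohol 15. A tertiary alkoxide cannot be alkylated or arylated at this position, so the polarity is reversed: C3 becomes a rhodium carbenoid that inserts into the O–H bond. The neighbouring cut, building the ether before the pyrone ring, costs more steps and exposes a (Z)-enynol alkoxide to cyclisation. The forward step needs O–H insertion to win over addition to the π bonds of 15.

8 comes from pyrone 7 by diazo transfer at C3. 7 is cut at C4–C5 and O1–C2, giving dioxo ester 6 and then ester 4 plus methyl acetoacetate 5. This polyketide-type assembly places alkyl at C6, H at C5 and OH at C4 without any regiochemical choice. 4 is cut at the aryl–CH2 bond into aryl bromide 2 and the functionalised alkylzinc reagent 3; 2 comes from phenol 1. The chain is thus made by one sp2–sp3 coupling, with no carbonyl to remove later.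

Alcohol 15 is cut at its two C–CH3 bonds to ester 13, by way of ketone 14. 13 is cut at the alkene–alkyne bond into (Z)-iodoacrylate 12 and skipped enyne 11; the Z geometry is bought with 12 and kept. 11 is cut at the propargylic C–C bond into ethynylmagnesium bromide 9 and prenyl bromide 10.

## Roads not taken

**Alternative 1:** keep ring B aromatic throughout, the route most chemists would draw first. A catechol aldehyde gives 8-hydroxy-2,2-dimethyl-2H-chromene-6-carbaldehyde A1 through Claisen rearrangement of a 1,1-dimethylpropargyl aryl ether. Prenyl is then introduced at C5 by halogenation and cross-coupling, and aldol condensation with a ring A methyl ketone gives chalcone A2, which is reduced to the propane chain. C5 must be functionalised in preference to C7, although both are ortho to the formyl group and C5 is the more hindered. The enone of A2 must be reduced to three CH2 groups beside a chromene alkene and a prenyl alkene, which hydrogenation does not distinguish. Three phenolic oxygens also need separate protecting group steps. The chosen plan fixes every ring B substituent by construction and never has a carbonyl in the chain.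

**Alternative 2:** benzannulation through a dienylketene. Ring B is cut into a vinylketene, from a cyclobutenone such as A3, and a heteroatom-substituted alkyne (Danheiser benzannulation), or into an alkenyl chromium carbene complex, an alkyne and CO. The forward sequence is [2+2] cycloaddition, four-electron ring opening and six-electron ring closure. These reactions place the two oxygens 1,3 or 1,4 on the new ring, and ring B needs them 1,2. Every mapping therefore leaves an oxygen to delete or asks for a dialkoxyalkyne, and ring C would still have to be added afterwards. The pyrone route gives the 1,2 pattern directly and closes ring C in the same step.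

**Alternative 3:** a partly saturated ring B aromatised late. A six-membered cyclic 1,3-diketone and the C5 enal give 2,2-dimethyl-2,6,7,8-tetrahydro-5H-chromen-5-one A4 by Knoevenagel condensation and oxa-six-electron electrocyclisation. This would be followed by enolate alkylation at C6 with a ring A propyl iodide, addition of a prenyl metal to the C5 carbonyl, dehydration and aromatisation. Ring C and the C5/C6 substituents come easily, but C8 has no oxygen. It would have to be introduced at the γ position of a vinylogous ester, where enolisation does not occur. The prenyl metal can also add through either end, and the aromatising oxidant meets a prenyl group. The chosen plan carries the C8 oxygen in the pyrone from the start.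

Key step: step 10

## Steps

**Step 1**
Reactants: 1 4-bromo-3-methoxyphenol
Product: 2 (4-bromo-3-methoxyphenoxy)triisopropylsilane
Conditions: TIPSCl, imidazole, DMF, rt
Reagents that add atoms: chlorotriisopropylsilane, CC(C)[Si](Cl)(C(C)C)C(C)C
Why: Silyl ether formation on a phenol; the triisopropylsilyl ether is chosen because it must survive the organozinc, enolate dianion, DBU and 180 °C steps and still fall to fluoride at the end.

**Step 2**
Reactants: 2 (4-bromo-3-methoxyphenoxy)triisopropylsilane; 3 4-ethoxy-4-oxobutylzinc bromide (commercial THF solution)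
Product: 4 ethyl 4-[2-methoxy-4-(triisopropylsilyloxy)phenyl]butanoate
Conditions: Pd(OAc)2 (2 mol%), SPhos (4 mol%), THF, 25 → 50 °C
Reagents that add atoms: none
Why: Negishi coupling of an aryl bromide with a primary alkylzinc halide; the dialkylbiarylphosphine favours oxidative addition into the electron-rich ortho-substituted bromide and reductive elimination over β-hydride elimination, and the ester is inert to zinc.

**Step 3**
Reactants: 4 ethyl 4-[2-methoxy-4-(triisopropylsilyloxy)phenyl]butanoate; 5 methyl acetoacetate
Product: 7 4-hydroxy-6-{3-[2-methoxy-4-(triisopropylsilyloxy)phenyl]propyl}-2H-pyran-2-one, via dioxo ester 6 (not isolated)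
Conditions: 5 (2.2 equiv), NaH then n-BuLi, THF, 0 °C; add 4, 0 °C → rt; aq. HCl quench; crude 6, DBU (1.5 equiv), PhMe, 110 °C; acidic work-up
Reagents that add atoms: none
Why: Claisen-type acylation of the acetoacetate dianion at its terminal carbon by the ester gives the 3,5-dioxo ester 6, whose C5 enol oxygen closes onto the methyl ester under DBU (lactonisation) to the 4-hydroxy-2-pyrone. Two equivalents of dianion are used because the product consumes one.

**Step 4**
Reactants: 7 4-hydroxy-6-{3-[2-methoxy-4-(triisopropylsilyloxy)phenyl]propyl}-2H-pyran-2-one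
Product: 8 3-diazo-6-{3-[2-methoxy-4-(triisopropylsilyloxy)phenyl]propyl}-2H-pyran-2,4(3H)-dione
Conditions: 4-acetamidobenzenesulfonyl azide, Et3N, MeCN, 0 °C → rt
Reagents that add atoms: 4-acetamidobenzenesulfonyl azide, CC(=O)Nc1ccc(cc1)S(=O)(=O)N=[N+]=[N-]
Why: Regitz diazo transfer to C3 of the 4-hydroxy-2-pyrone, which reacts as a cyclic 1,3-dicarbonyl compound; this is established for 4-hydroxy-6-methyl-2-pyrone and 4-hydroxycoumarin.

**Step 5**
Reactants: 9 ethynylmagnesium bromide (commercial THF solution); 10 prenyl bromide (1-bromo-3-methylbut-2-ene)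
Product: 11 5-methylhex-4-en-1-yne
Conditions: CuCl (5 mol%), THF, 0 → 40 °C; distillation
Reagents that add atoms: none
Why: Copper-catalysed allylic substitution of the prenyl halide by an alkynyl Grignard reagent; attack at the primary carbon should give the linear skipped enyne, and any branched isomer is removed by distillation.

**Step 6**
Reactants: 11 5-methylhex-4-en-1-yne; 12 ethyl (Z)-3-iodoacrylate
Product: 13 ethyl (Z)-8-methylnona-2,7-dien-4-ynoate
Conditions: PdCl2(PPh3)2 (2 mol%), CuI (4 mol%), Et3N, THF, 0 °C → rt
Reagents that add atoms: none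
Why: Sonogashira coupling of a (Z)-β-iodoacrylate with a terminal alkyne proceeds with retention of alkene geometry, which sets the only stereo-element of the route. A tertiary amine at low temperature avoids conjugate addition and isomerisation of the 1,4-enyne.

**Step 7**
Reactants: 13 ethyl (Z)-8-methylnona-2,7-dien-4-ynoate
Product: 15 (Z)-2,9-dimethyldeca-3,8-dien-5-yn-2-ol, via methyl ketone 14 (not isolated)
Conditions: MeLi (3 equiv), CeCl3, THF, −78 °C; aq. NH4Cl; base-washed silica
Reagents that add atoms: methyllithium, [Li]C
Why: Double 1,2-addition of the methylcerium reagent to the ester by way of ketone 14; the organocerium suppresses conjugate addition and enolisation, so the Z alkene is untouched. The alcohol is made after the palladium/copper step so that the (Z)-enynol never meets a metal that could cycloisomerise it.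

**Step 8**
Reactants: 8 3-diazo-6-{3-[2-methoxy-4-(triisopropylsilyloxy)phenyl]propyl}-2H-pyran-2,4(3H)-dione; 15 (Z)-2,9-dimethyldeca-3,8-dien-5-yn-2-ol
Product: 16 3-{[(3Z)-2,9-dimethyldeca-3,8-dien-5-yn-2-yl]oxy}-4-hydroxy-6-{3-[2-methoxy-4-(triisopropylsilyloxy)phenyl]propyl}-2H-pyran-2-one
Conditions: Rh2(OAc)4 (2 mol%), 15 (3 equiv, excess recovered), PhF, 70 °C, slow addition of 8
Reagents that add atoms: none
Why: Rhodium carbenoid O–H insertion of a cyclic 2-diazo-1,3-dicarbonyl compound into an alcohol; the insertion product tautomerises to the 4-hydroxy-2-pyrone, so the hindered tertiary C–O bond at pyrone C3 is made without any substitution at the tertiary carbon. Excess alcohol and slow addition of 8 favour O–H insertion over addition to the π bonds.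

**Step 9**
Reactants: 16 3-{[(3Z)-2,9-dimethyldeca-3,8-dien-5-yn-2-yl]oxy}-4-hydroxy-6-{3-[2-methoxy-4-(triisopropylsilyloxy)phenyl]propyl}-2H-pyran-2-one
Product: 17 3-{[(3Z)-2,9-dimethyldeca-3,8-dien-5-yn-2-yl]oxy}-6-{3-[2-methoxy-4-(triisopropylsilyloxy)phenyl]propyl}-4-(triisopropylsilyloxy)-2H-pyran-2-one
Conditions: TIPSCl, imidazole, CH2Cl2, 0 °C → rt
Reagents that add atoms: chlorotriisopropylsilane, CC(C)[Si](Cl)(C(C)C)C(C)C
Why: O-silylation of the acidic 4-hydroxyl (a vinylogous acid) on the 2-pyrone tautomer; it removes the proton that would catalyse ionisation of the tertiary allylic ether on heating and becomes the C8 silyl ether of ring B.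

**Step 10**
Reactants: 17 3-{[(3Z)-2,9-dimethyldeca-3,8-dien-5-yn-2-yl]oxy}-6-{3-[2-methoxy-4-(triisopropylsilyloxy)phenyl]propyl}-4-(triisopropylsilyloxy)-2H-pyran-2-one
Product: 19 6-{3-[2-methoxy-4-(triisopropylsilyloxy)phenyl]propyl}-2,2-dimethyl-5-(3-methylbut-2-en-1-yl)-8-(triisopropylsilyloxy)-2H-chromene (bis-silyl ether of kazinol N), via bicyclic lactone 18 (not isolated)
Conditions: o-dichlorobenzene (0.01 M), BHT (0.1 equiv), 180 °C, sealed silylated vessel, argon
Reagents that add atoms: none
Why: Heating brings the alkyne over the pyrone diene C3=C4–C5=C6, and an intramolecular [4+2] cycloaddition joins C3 to the vinyl-bearing alkyne carbon and C6 to the prenyl-bearing one; the resulting 2-oxabicyclo[2.2.2]octadienone 18 expels CO2 by retro-[4+2] and aromatises to ring B of 19. The closest known reaction type is the thermal intramolecular Diels–Alder reaction and decarboxylation of 2-pyrones that carry a tethered unactivated alkyne, which is used to make fused and even strained benzene rings. Ring C closes as a six-membered ring in the fused mode of a type 1 intramolecular Diels–Alder reaction through the four-atom tether (O, CMe2, CH=CH), and ring B closes as the cycloadduct ring itself; the Z alkene and the gem-dimethyl group hold the alkyne within reach of C3. No stereocentre has to be controlled, since the two bridgehead centres of 18 are fixed by the bicycle and vanish with CO2. The step needs regioselectivity, and the tether enforces it because the inner alkyne carbon can reach only C3, so prenyl lands at C5 and the chain at C6 without any directing effect. It also needs the cycloaddition to win over [3,3] shift of the allyl enol ether onto C4 and over heterolysis of the tertiary C–O bond: C4 is blocked by the bulky silyloxy group, the Z-alkynyl terminus disfavours the chair transition state, the acidic hydroxyl is masked, and only the cycloaddition is made irreversible by loss of CO2. The prenyl alkene cannot reach the diene, and ring A is a spectator.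

**Step 11**
Reactants: 19 6-{3-[2-methoxy-4-(triisopropylsilyloxy)phenyl]propyl}-2,2-dimethyl-5-(3-methylbut-2-en-1-yl)-8-(triisopropylsilyloxy)-2H-chromene
Product: 20 kazinol N, 6-[3-(4-hydroxy-2-methoxyphenyl)propyl]-2,2-dimethyl-5-(3-methylbut-2-en-1-yl)-2H-chromen-8-ol
Conditions: Bu4NF (2.5 equiv), AcOH (2.5 equiv), THF, 0 °C, degassed
Reagents that add atoms: none
Why: Fluoride cleavage of both aryl silyl ethers; the acetic acid buffer keeps the electron-rich phenols from aerial oxidation as phenoxides, and the chromene and prenyl alkenes are inert to fluoride.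

## Compound list

1 | 4-bromo-3-methoxyphenol | COc1cc(O)ccc1Br | starting material
2 | (4-bromo-3-methoxyphenoxy)triisopropylsilane | COc1cc(O[Si](C(C)C)(C(C)C)C(C)C)ccc1Br | intermediate
3 | 4-ethoxy-4-oxobutylzinc bromide | CCOC(=O)CCC[Zn]Br | starting material
4 | ethyl 4-[2-methoxy-4-(triisopropylsilyloxy)phenyl]butanoate | CCOC(=O)CCCc1ccc(O[Si](C(C)C)(C(C)C)C(C)C)cc1OC | intermediate
5 | methyl acetoacetate | COC(=O)CC(C)=O | starting material
6 | methyl 8-[2-methoxy-4-(triisopropylsilyloxy)phenyl]-3,5-dioxooctanoate | COC(=O)CC(=O)CC(=O)CCCc1ccc(O[Si](C(C)C)(C(C)C)C(C)C)cc1OC | intermediate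
7 | 4-hydroxy-6-{3-[2-methoxy-4-(triisopropylsilyloxy)phenyl]propyl}-2H-pyran-2-one | O=C1C=C(O)C=C(CCCc2ccc(O[Si](C(C)C)(C(C)C)C(C)C)cc2OC)O1 | intermediate
8 | 3-diazo-6-{3-[2-methoxy-4-(triisopropylsilyloxy)phenyl]propyl}-2H-pyran-2,4(3H)-dione | [N-]=[N+]=C1C(=O)OC(CCCc2ccc(O[Si](C(C)C)(C(C)C)C(C)C)cc2OC)=CC1=O | intermediate
9 | ethynylmagnesium bromide | C#C[Mg]Br | starting material
10 | prenyl bromide (1-bromo-3-methylbut-2-ene) | CC(C)=CCBr | starting material
11 | 5-methylhex-4-en-1-yne | C#CCC=C(C)C | intermediate
12 | ethyl (Z)-3-iodoacrylate | CCOC(=O)/C=C\I | starting material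
13 | ethyl (Z)-8-methylnona-2,7-dien-4-ynoate | CCOC(=O)/C=C\C#CCC=C(C)C | intermediate
14 | (Z)-9-methyldeca-3,8-dien-5-yn-2-one | CC(=O)/C=C\C#CCC=C(C)C | intermediate
15 | (Z)-2,9-dimethyldeca-3,8-dien-5-yn-2-ol | CC(C)(O)/C=C\C#CCC=C(C)C | intermediate
16 | 3-{[(3Z)-2,9-dimethyldeca-3,8-dien-5-yn-2-yl]oxy}-4-hydroxy-6-{3-[2-methoxy-4-(triisopropylsilyloxy)phenyl]propyl}-2H-pyran-2-one | O=C1OC(CCCc2ccc(O[Si](C(C)C)(C(C)C)C(C)C)cc2OC)=CC(O)=C1OC(C)(C)/C=C\C#CCC=C(C)C | intermediate
17 | 3-{[(3Z)-2,9-dimethyldeca-3,8-dien-5-yn-2-yl]oxy}-6-{3-[2-methoxy-4-(triisopropylsilyloxy)phenyl]propyl}-4-(triisopropylsilyloxy)-2H-pyran-2-one | O=C1OC(CCCc2ccc(O[Si](C(C)C)(C(C)C)C(C)C)cc2OC)=CC(O[Si](C(C)C)(C(C)C)C(C)C)=C1OC(C)(C)/C=C\C#CCC=C(C)C | intermediate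
18 | Diels–Alder adduct of 17, a 2-oxabicyclo[2.2.2]octa-5,7-dien-3-one with the 2,2-dimethyl-2H-pyran ring fused at the former pyrone C3 (racemic; the two bridgehead centres are fixed relative to each other by the bicycle) | O=C1OC2(CCCc3ccc(O[Si](C(C)C)(C(C)C)C(C)C)cc3OC)C=C(O[Si](C(C)C)(C(C)C)C(C)C)C1(OC(C)(C)C=C4)C4=C2CC=C(C)C | intermediate
19 | 6-{3-[2-methoxy-4-(triisopropylsilyloxy)phenyl]propyl}-2,2-dimethyl-5-(3-methylbut-2-en-1-yl)-8-(triisopropylsilyloxy)-2H-chromene | COc1cc(O[Si](C(C)C)(C(C)C)C(C)C)ccc1CCCc1cc(O[Si](C(C)C)(C(C)C)C(C)C)c2c(c1CC=C(C)C)C=CC(C)(C)O2 | intermediate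
20 | kazinol N | COc1cc(O)ccc1CCCc1cc(O)c2c(c1CC=C(C)C)C=CC(C)(C)O2 | target

## Step count and risk

Total step count: 11. Longest linear sequence: 8 steps (steps 1, 2, 3, 4, 8, 9, 10, 11); steps 5 to 7 form the second branch, which joins at step 8.

**Step 10 (key step).** The most likely failure is that the tertiary allylic enol ether leaves by [3,3] shift onto C4 or by heterolysis of its C–O bond before the cycloaddition occurs. The cycloaddition has no electronic help, because the diene is electron-rich and the enyne is neutral. The fallback keeps the pyrone-to-arene idea but changes the dienophile and removes the allylic ether; it sets out from 8 and 11 and returns at 19.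
- Commercial ethyl 3-hydroxy-3-methylbutanoate is converted (MeNHOMe·HCl, i-PrMgCl) into 3-hydroxy-N-methoxy-N,3-dimethylbutanamide F1.
- The lithium acetylide of 11 adds to it to give the ynone alcohol 2-hydroxy-2,9-dimethyldec-8-en-5-yn-4-one F2.
- Rh2(OAc)4-catalysed O–H insertion with 8 gives the 3-alkoxy-4-hydroxypyrone F3, and TIPSCl/imidazole gives its silyl ether F4.
- The ynone is an activated dienophile matched to the electron-rich pyrone and the tether is saturated, so cycloaddition should proceed in toluene at about 110 °C through cycloadduct F5, with loss of CO2, to chroman-4-one F6.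
- NaBH4 reduction gives chroman-4-ol F7, and acid-catalysed dehydration (catalytic p-TsOH, toluene) gives 19.

**Step 8.** The rhodium carbenoid may be captured by the alkyne or alkenes of 15 (furan or cyclopropane formation) or by the acidic enol of the product, because the tertiary hydroxyl is a slow partner. The fallback sets out from 12 and 8 and returns at 16.
- MeLi/CeCl3 converts 12 into (Z)-4-iodo-2-methylbut-3-en-2-ol F8, a small alcohol without an alkyne that can be used in large excess.
- O–H insertion with 8 gives 4-hydroxy-3-{[(Z)-4-iodo-2-methylbut-3-en-2-yl]oxy}-6-{3-[2-methoxy-4-(triisopropylsilyloxy)phenyl]propyl}-2H-pyran-2-one F9.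
- Sonogashira coupling of F9 with 11 (PdCl2(PPh3)2, CuI, Et3N) attaches the enyne after the carbenoid step and gives 16.

**Step 3.** Acylation of the dianion by an unactivated ethyl ester may stall, because proton transfer from the product quenches the dianion, and the aryl silyl ether may be lost during the DBU lactonisation. The fallback replaces ring construction by alkylation of a preformed pyrone; it sets out from 2 and returns at 7.
- Bromine–lithium exchange on 2 (n-BuLi, −78 °C) and opening of ethylene oxide (BF3·OEt2) give 2-[2-methoxy-4-(triisopropylsilyloxy)phenyl]ethan-1-ol F10.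
- I2, PPh3 and imidazole give [4-(2-iodoethyl)-3-methoxyphenoxy]triisopropylsilane F11.
- The dilithio dianion of commercial 4-hydroxy-6-methyl-2H-pyran-2-one is alkylated at its methyl carbon by F11 to give 7.

**Step 5.** Substitution may occur at the tertiary end of the prenyl unit, the volatile enyne may be lost on isolation, and base may isomerise the skipped enyne to an allene. The fallback builds the 1,4-enyne on a non-volatile ester; it sets out from 12 and returns at 13.
- Sonogashira coupling of 12 with ethynyltrimethylsilane gives ethyl (Z)-5-(trimethylsilyl)pent-2-en-4-ynoate F12.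
- Buffered desilylation (Bu4NF, AcOH) gives ethyl (Z)-pent-2-en-4-ynoate F13.
- CuI-catalysed coupling of the terminal alkyne with 10 (K2CO3, NaI, DMF) gives 13.

## Further compounds

F1 | step 10 | 3-hydroxy-N-methoxy-N,3-dimethylbutanamide | CON(C)C(=O)CC(C)(C)O
F2 | step 10 | 2-hydroxy-2,9-dimethyldec-8-en-5-yn-4-one | CC(C)(O)CC(=O)C#CCC=C(C)C
F3 | step 10 | 3-[(2,9-dimethyl-4-oxodec-8-en-5-yn-2-yl)oxy]-4-hydroxy-6-{3-[2-methoxy-4-(triisopropylsilyloxy)phenyl]propyl}-2H-pyran-2-one | O=C1OC(CCCc2ccc(O[Si](C(C)C)(C(C)C)C(C)C)cc2OC)=CC(O)=C1OC(C)(C)CC(=O)C#CCC=C(C)C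
F4 | step 10 | 3-[(2,9-dimethyl-4-oxodec-8-en-5-yn-2-yl)oxy]-6-{3-[2-methoxy-4-(triisopropylsilyloxy)phenyl]propyl}-4-(triisopropylsilyloxy)-2H-pyran-2-one | O=C1OC(CCCc2ccc(O[Si](C(C)C)(C(C)C)C(C)C)cc2OC)=CC(O[Si](C(C)C)(C(C)C)C(C)C)=C1OC(C)(C)CC(=O)C#CCC=C(C)C
F5 | step 10 | Diels–Alder adduct of F4, a 2-oxabicyclo[2.2.2]octa-5,7-dien-3-one with a fused 2,2-dimethyltetrahydropyran-4-one ring (racemic) | O=C1OC2(CCCc3ccc(O[Si](C(C)C)(C(C)C)C(C)C)cc3OC)C=C(O[Si](C(C)C)(C(C)C)C(C)C)C1(OC(C)(C)CC4=O)C4=C2CC=C(C)C
F6 | step 10 | 6-{3-[2-methoxy-4-(triisopropylsilyloxy)phenyl]propyl}-2,2-dimethyl-5-(3-methylbut-2-en-1-yl)-8-(triisopropylsilyloxy)chroman-4-one | COc1cc(O[Si](C(C)C)(C(C)C)C(C)C)ccc1CCCc1cc(O[Si](C(C)C)(C(C)C)C(C)C)c2c(c1CC=C(C)C)C(=O)CC(C)(C)O2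
F7 | step 10 | 6-{3-[2-methoxy-4-(triisopropylsilyloxy)phenyl]propyl}-2,2-dimethyl-5-(3-methylbut-2-en-1-yl)-8-(triisopropylsilyloxy)chroman-4-ol (racemic) | COc1cc(O[Si](C(C)C)(C(C)C)C(C)C)ccc1CCCc1cc(O[Si](C(C)C)(C(C)C)C(C)C)c2c(c1CC=C(C)C)C(O)CC(C)(C)O2
F8 | step 8 | (Z)-4-iodo-2-methylbut-3-en-2-ol | CC(C)(O)/C=C\I
F9 | step 8 | 4-hydroxy-3-{[(Z)-4-iodo-2-methylbut-3-en-2-yl]oxy}-6-{3-[2-methoxy-4-(triisopropylsilyloxy)phenyl]propyl}-2H-pyran-2-one | O=C1OC(CCCc2ccc(O[Si](C(C)C)(C(C)C)C(C)C)cc2OC)=CC(O)=C1OC(C)(C)/C=C\I
F10 | step 3 | 2-[2-methoxy-4-(triisopropylsilyloxy)phenyl]ethan-1-ol | OCCc1ccc(O[Si](C(C)C)(C(C)C)C(C)C)cc1OC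
F11 | step 3 | [4-(2-iodoethyl)-3-methoxyphenoxy]triisopropylsilane | ICCc1ccc(O[Si](C(C)C)(C(C)C)C(C)C)cc1OC
F12 | step 5 | ethyl (Z)-5-(trimethylsilyl)pent-2-en-4-ynoate | CCOC(=O)/C=C\C#C[Si](C)(C)C
F13 | step 5 | ethyl (Z)-pent-2-en-4-ynoate | CCOC(=O)/C=C\C#C
A1 | alternative 1 | 8-hydroxy-2,2-dimethyl-2H-chromene-6-carbaldehyde | O=Cc1cc(O)c2OC(C)(C)C=Cc2c1
A2 | alternative 1 | (E)-1-(4-hydroxy-2-methoxyphenyl)-3-[8-hydroxy-2,2-dimethyl-5-(3-methylbut-2-en-1-yl)-2H-chromen-6-yl]prop-2-en-1-one | COc1cc(O)ccc1C(=O)/C=C/c1cc(O)c2OC(C)(C)C=Cc2c1CC=C(C)C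
A3 | alternative 2 | 3-{3-[2-methoxy-4-(triisopropylsilyloxy)phenyl]propyl}cyclobut-2-en-1-one | O=C1C=C(CCCc2ccc(O[Si](C(C)C)(C(C)C)C(C)C)cc2OC)C1
A4 | alternative 3 | 2,2-dimethyl-2,6,7,8-tetrahydro-5H-chromen-5-one | CC1(C)C=CC2=C(CCCC2=O)O1
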